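**Strategy**

The target is a labdane-type trans-decalin (rings A and B: gem-dimethyl C4, C5–H, quaternary C10 with its methyl, C8=C9 alkene) carrying a dienyl butenolide chain on C9. Rings A and B together with C11–C13 have the head-to-tail isoprenoid pattern of (5E,9E)-farnesylacetone, so everything rests on one disconnection: an enzymatic cationic bicyclisation. A squalene–hopene cyclase folds the acyclic trienone, forms C4–C5 and C9–C10 and lets the ketone oxygen capture C8, delivering sclareol oxide with the C5 and C10 configurations of the target in a single operation. Acid then opens the enol ether to the C8=C9 ketone, and alkyne formation, vinylation, nickel hydrohydroxymethylation and a Heck coupling complete the chain.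

Key step: step 3

Remark on numbering: labdane numbering is used for the core (C1–C10; C17 = methyl on C8; C18/C19 = gem-dimethyl on C4; C20 = methyl on C10). The chain is C11, C12, C13 (bears CH2OH), C14, C15, C16 (bonded to the butenolide).

Remark on structures: the stereodescriptors of precursor, cyclisation product and target were checked against each other. Compound 7 is (5S,8R,9R,10S) and the target (5S,10S), the normal labdane series, so no structure needed correction.

Remark on step 4: the thermodynamic preference for the open C8=C9 ketone over the enol ether is an assumption based on strain and entropy arguments, not an established fact for this substrate.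

Remark on step 7: paraformaldehyde is assumed to act as the terminal reductant, leaving a formate ester; the methanolysis in the work-up covers that case.

**Route**

Step 1
Reactants: 1 (2E,6E)-farnesol
Product: 2 (2E,6E)-farnesyl bromide
Conditions: PBr3 (0.4 equiv), Et2O, −10 °C → 0 °C
Reagents that add atoms: phosphorus tribromide, BrP(Br)Br
Why: Low-temperature PBr3 bromination proceeds by SN2 displacement of the primary allylic phosphite ester by bromide, which keeps both E alkenes and avoids allylic transposition.

Step 2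
Reactants: 2 (2E,6E)-farnesyl bromide; 3 ethyl acetoacetate
Product: 6 (5E,9E)-farnesylacetone, via keto ester 4 (not isolated), via keto acid 5 (not isolated)
Conditions: NaH, 3 (2 equiv), THF, 0 °C → rt; then 2 M aq. NaOH, MeOH, 60 °C; then 2 M HCl, 50 °C
Reagents that add atoms: none
Why: Acetoacetic ester ketone synthesis: the sodium enolate of 3 (in excess to suppress dialkylation) is C-alkylated by the primary allylic bromide in an SN2 reaction, and saponification followed by acid-promoted decarboxylation of the β-keto acid leaves the methyl ketone with both trisubstituted alkenes untouched.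

Step 3
Reactants: 6 (5E,9E)-farnesylacetone
Product: 7 sclareol oxide [(4aR,6aS,10aS,10bR)-3,4a,7,7,10a-pentamethyl-4a,5,6,6a,7,8,9,10,10a,10b-decahydro-1H-benzo[f]chromene]
Conditions: squalene–hopene cyclase (one enzyme from a panel, chosen to give 7 in the drawn configuration; recombinant E. coli whole cells), citrate buffer pH 6.0, 0.2% Triton X-100, 30 °C
Reagents that add atoms: none
Why: The active-site aspartic acid protonates C3 of the terminal C3=C4 alkene and the chair–chair prefolded chain collapses in a cationic polyene (cation–olefin) cyclisation, the closest known reaction type being the bicyclisation of homofarnesol, homofarnesic acid and farnesylacetone-type ketones by these cyclases. Ring A closes by 6-endo attack of the C5=C10 alkene on C4 (C4–C5 bond), ring B by 6-endo attack of the C8=C9 alkene on C10 (C9–C10 bond), and ring C by six-membered capture of the tertiary C8 cation by the ketone oxygen, the oxocarbenium ion then losing H12 to give the enol ether. C5 and C10 arise from anti addition across the 9E alkene of 6 in a chair (trans ring fusion), C9 and C8 from anti addition across the 5E alkene (9α-H, 8α-O, 8β-CH3), so the relative configuration follows from the E,E geometry and the absolute configuration (5S,8R,9R,10S) from the fold imposed by the enzyme. The step needs initiation at the terminal alkene only and termination by oxygen instead of proton loss or water; the isopropylidene end is the alkene that reaches the acid site, and the ketone oxygen reaches C8 through a strain-free six-membered ring.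

Step 4
Reactants: 7 sclareol oxide
Product: 9 4-[(4aS,8aS)-2,5,5,8a-tetramethyl-3,4,4a,5,6,7,8,8a-octahydronaphthalen-1-yl]butan-2-one, via 8α-hydroxy ketone 8 (not isolated)
Conditions: 57% aq. HI (0.2 equiv), toluene, 85 °C
Reagents that add atoms: water, O
Why: Acid-catalysed enol ether hydrolysis followed by E1 dehydration and alkene isomerisation under thermodynamic control: water opens the protonated enol ether to the 8α-hydroxy ketone (the new carbonyl oxygen comes from water), the tertiary C8 alcohol ionises, and reversible HI-mediated protonation–elimination should funnel the Δ7 and exocyclic isomers (and any re-closed 7) to the tetrasubstituted C8=C9 alkene, whose open-chain form should be favoured at 85 °C by entropy and by release of the 1,3-diaxial C17/C20 methyl repulsion present in 7; C5 and C10 are not involved.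

Step 5
Reactants: 9 4-[(4aS,8aS)-2,5,5,8a-tetramethyl-3,4,4a,5,6,7,8,8a-octahydronaphthalen-1-yl]butan-2-one
Product: 11 (4aS,8aS)-5-(but-3-yn-1-yl)-1,1,4a,6-tetramethyl-1,2,3,4,4a,7,8,8a-octahydronaphthalene, via enol phosphate 10 (not isolated)
Conditions: LiN(i-Pr)2 (1.1 equiv), THF, −78 °C; ClP(O)(OEt)2, −78 °C → rt; then LiN(i-Pr)2 (2.3 equiv), −78 °C → rt; aq. NH4Cl
Reagents that add atoms: none
Why: Methyl ketone to terminal alkyne by the enol phosphate elimination method: kinetic deprotonation at the C14 methyl group, O-phosphorylation, and base-induced E2 loss of diethyl phosphate from the terminal enol phosphate give the acetylide, while the tetrasubstituted alkene and both stereocentres are inert to the amide base.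

Step 6
Reactants: 11 (4aS,8aS)-5-(but-3-yn-1-yl)-1,1,4a,6-tetramethyl-1,2,3,4,4a,7,8,8a-octahydronaphthalene; 12 vinyl bromide
Product: 13 (4aS,8aS)-5-(hex-5-en-3-yn-1-yl)-1,1,4a,6-tetramethyl-1,2,3,4,4a,7,8,8a-octahydronaphthalene
Conditions: PdCl2(PPh3)2 (2 mol%), CuI (4 mol%), i-Pr2NH, THF, rt (12 as 1.0 M solution in THF, sealed flask)
Reagents that add atoms: none
Why: Sonogashira coupling: oxidative addition of the vinyl bromide to zerovalent palladium, transmetalation from the copper acetylide and reductive elimination form the C14–C15 bond, and no other group in 11 reacts under these mild amine conditions.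

Step 7
Reactants: 13 (4aS,8aS)-5-(hex-5-en-3-yn-1-yl)-1,1,4a,6-tetramethyl-1,2,3,4,4a,7,8,8a-octahydronaphthalene
Product: 15 (2E)-2-{2-[(4aS,8aS)-2,5,5,8a-tetramethyl-3,4,4a,5,6,7,8,8a-octahydronaphthalen-1-yl]ethyl}penta-2,4-dien-1-ol, via formate ester 14 (not isolated)
Conditions: Ni(cod)2 (10 mol%), PCy3 (20 mol%), (CH2O)n (4 equiv), toluene, 75 °C; then K2CO3 (cat.), MeOH, rt
Reagents that add atoms: paraformaldehyde (as formaldehyde), C=O
Why: Nickel-catalysed reductive alkyne–aldehyde coupling (hydrohydroxymethylation): oxidative cyclisation of the enyne and formaldehyde on zerovalent nickel forms the new C–C bond at C13, the alkyne carbon remote from the coordinating vinyl group, a second formaldehyde acts as hydride donor (leaving the formate ester, cleaved by methanolysis), and the cis delivery of carbon and hydrogen across the alkyne sets the 13E geometry with CH2OH cis to H14.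

Step 8
Reactants: 15 (2E)-2-{2-[(4aS,8aS)-2,5,5,8a-tetramethyl-3,4,4a,5,6,7,8,8a-octahydronaphthalen-1-yl]ethyl}penta-2,4-dien-1-ol; 16 4-bromofuran-2(5H)-one
Product: 17 4-{(1E,3E)-4-(hydroxymethyl)-6-[(4aS,8aS)-2,5,5,8a-tetramethyl-3,4,4a,5,6,7,8,8a-octahydronaphthalen-1-yl]hexa-1,3-dien-1-yl}furan-2(5H)-one
Conditions: Pd(OAc)2 (5 mol%), P(o-tol)3 (10 mol%), NaHCO3, n-Bu4NBr, DMF, 60 °C
Reagents that add atoms: none
Why: Mizoroki–Heck vinylation: oxidative addition of the β-bromo butenolide, syn carbopalladation of the terminal C15=C16 alkene with carbon going to the unsubstituted C16, and syn β-hydride elimination should deliver the conjugated 15E triene, while the bicarbonate base spares the lactone and the tri- and tetrasubstituted alkenes are too hindered to insert.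

**Compound list**

1 | (2E,6E)-farnesol | CC(C)=CCC/C(C)=C/CC/C(C)=C/CO | starting material
2 | (2E,6E)-farnesyl bromide | CC(C)=CCC/C(C)=C/CC/C(C)=C/CBr | intermediate
3 | ethyl acetoacetate | CCOC(=O)CC(C)=O | starting material
4 | ethyl (4E,8E)-2-acetyl-5,9,13-trimethyltetradeca-4,8,12-trienoate (racemic at C2, not isolated) | CCOC(=O)C(C(C)=O)C/C=C(\C)CC/C=C(\C)CCC=C(C)C | intermediate
5 | (4E,8E)-2-acetyl-5,9,13-trimethyltetradeca-4,8,12-trienoic acid (racemic at C2, not isolated) | OC(=O)C(C(C)=O)C/C=C(\C)CC/C=C(\C)CCC=C(C)C | intermediate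
6 | (5E,9E)-farnesylacetone, (5E,9E)-6,10,14-trimethylpentadeca-5,9,13-trien-2-one | CC(=O)CC/C=C(\C)CC/C=C(\C)CCC=C(C)C | intermediate
7 | sclareol oxide, (4aR,6aS,10aS,10bR)-3,4a,7,7,10a-pentamethyl-4a,5,6,6a,7,8,9,10,10a,10b-decahydro-1H-benzo[f]chromene | C[C@@]14OC(C)=CC[C@@H]4[C@@]2(C)CCCC(C)(C)[C@@H]2CC1 | intermediate
8 | 4-[(1R,2R,4aS,8aS)-2-hydroxy-2,5,5,8a-tetramethyldecahydronaphthalen-1-yl]butan-2-one (8α-hydroxy ketone, not isolated) | CC(=O)CC[C@@H]1[C@@]2(C)CCCC(C)(C)[C@@H]2CC[C@@]1(C)O | intermediate
9 | 4-[(4aS,8aS)-2,5,5,8a-tetramethyl-3,4,4a,5,6,7,8,8a-octahydronaphthalen-1-yl]butan-2-one | CC1=C(CCC(C)=O)[C@@]2(C)CCCC(C)(C)[C@@H]2CC1 | intermediate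
10 | diethyl 4-[(4aS,8aS)-2,5,5,8a-tetramethyl-3,4,4a,5,6,7,8,8a-octahydronaphthalen-1-yl]but-1-en-2-yl phosphate (not isolated) | CC1=C(CCC(=C)OP(=O)(OCC)OCC)[C@@]2(C)CCCC(C)(C)[C@@H]2CC1 | intermediate
11 | (4aS,8aS)-5-(but-3-yn-1-yl)-1,1,4a,6-tetramethyl-1,2,3,4,4a,7,8,8a-octahydronaphthalene | CC1=C(CCC#C)[C@@]2(C)CCCC(C)(C)[C@@H]2CC1 | intermediate
12 | vinyl bromide | C=CBr | starting material
13 | (4aS,8aS)-5-(hex-5-en-3-yn-1-yl)-1,1,4a,6-tetramethyl-1,2,3,4,4a,7,8,8a-octahydronaphthalene | CC1=C(CCC#CC=C)[C@@]2(C)CCCC(C)(C)[C@@H]2CC1 | intermediate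
14 | (2E)-2-{2-[(4aS,8aS)-2,5,5,8a-tetramethyl-3,4,4a,5,6,7,8,8a-octahydronaphthalen-1-yl]ethyl}penta-2,4-dien-1-yl formate (not isolated) | CC1=C(CC/C(=C\C=C)COC=O)[C@@]2(C)CCCC(C)(C)[C@@H]2CC1 | intermediate
15 | (2E)-2-{2-[(4aS,8aS)-2,5,5,8a-tetramethyl-3,4,4a,5,6,7,8,8a-octahydronaphthalen-1-yl]ethyl}penta-2,4-dien-1-ol | CC1=C(CC/C(=C\C=C)CO)[C@@]2(C)CCCC(C)(C)[C@@H]2CC1 | intermediate
16 | 4-bromofuran-2(5H)-one | BrC1=CC(=O)OC1 | starting material
17 | 4-{(1E,3E)-4-(hydroxymethyl)-6-[(4aS,8aS)-2,5,5,8a-tetramethyl-3,4,4a,5,6,7,8,8a-octahydronaphthalen-1-yl]hexa-1,3-dien-1-yl}furan-2(5H)-one | CC1=C(CC/C(=C\C=C\C2=CC(=O)OC2)CO)[C@@]2(C)CCCC(C)(C)[C@@H]2CC1 | target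

**Step count and risks**

Total step count: 8. Longest linear sequence: 8 steps (1 → 2 → 6 → 7 → 9 → 11 → 13 → 15 → 17); compounds 3, 12 and 16 are commercial.

Step 3 carries the strategic weight by design, but it applies a cyclase reaction precedented for this substrate class. The three steps judged most likely to fail are steps 4, 7 and 8.

Step 4 (enol ether opening and alkene equilibration). The equilibration may stall at the trisubstituted Δ7 or the exocyclic alkene, the ketone oxygen may recapture the C8 cation and return 7, or prolonged acid may start a C20 methyl shift. The fallback sets out from 8 and comes back at 11. Compound 7 is hydrolysed under mild conditions (1 M HCl, THF, rt) and ketol 8 is isolated. Its tertiary alcohol is silylated with N-(trimethylsilyl)imidazole to 4-[(1R,2R,4aS,8aS)-2,5,5,8a-tetramethyl-2-(trimethylsilyloxy)decahydronaphthalen-1-yl]butan-2-one F1. The ketone is converted as in step 5, through the corresponding diethyl enol phosphate F2 (not isolated), into the silyloxy alkyne F3. n-Bu4NF then frees the hydroxy alkyne (1R,2R,4aS,8aS)-1-(but-3-yn-1-yl)-2,5,5,8a-tetramethyldecahydronaphthalen-2-ol F4. Dehydration with PPh3/I2 in CH2Cl2 at rt, a reagent pair that takes hindered tertiary alcohols to the most substituted alkene, should give 11. Because no carbonyl group is left when C8 ionises, re-closure cannot occur.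

Step 7 (nickel hydrohydroxymethylation). Regiocontrol in the oxidative cyclisation may erode, or the enyne may be consumed by nickel-mediated oligomerisation before formaldehyde is engaged. The fallback sets out from 11 and comes back at 15; it fixes the regiochemistry with a silyl group and a stoichiometric titanium–alkyne complex. The acetylide of 11 (n-BuLi, Me3SiCl, THF) gives the 1-trimethylsilyl alkyne F5. Its complex formed with Ti(O-i-Pr)4 and i-PrMgCl (2 equiv) at −50 °C is trapped with monomeric formaldehyde, which adds at the carbon β to silicon; hydrolysis with retention gives the (2E)-3-(trimethylsilyl) allylic alcohol F6. Iododesilylation with N-iodosuccinimide, with retention, gives the (2E)-3-iodo allylic alcohol F7. Stille coupling with tributyl(vinyl)stannane (Pd(PPh3)4, CuI, DMF) returns dienol 15.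

Step 8 (Heck coupling). The π-allylpalladium intermediate formed after carbopalladation of the diene may be diverted (β-hydride elimination towards the carbinol, or allylic substitution), or the base may degrade the butenolide. The fallback sets out from 11 and comes back at 17; it replaces the Heck reaction by a Suzuki–Miyaura coupling whose alkene geometry is carried in by the reagent. Sonogashira coupling of 11 with commercial (E)-2-bromovinylboronic acid MIDA ester gives the enynyl MIDA boronate F8. The nickel hydrohydroxymethylation of step 7, through the formate ester F9 (not isolated; cleaved with NaHCO3 in MeOH), gives the (1E,3E)-dienyl MIDA boronate F10. Slow-release coupling with 16 (Pd(OAc)2, SPhos, K3PO4, dioxane/water, 60 °C) should give 17.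

**Further compounds**

F1 | step 4 | 4-[(1R,2R,4aS,8aS)-2,5,5,8a-tetramethyl-2-(trimethylsilyloxy)decahydronaphthalen-1-yl]butan-2-one | CC(=O)CC[C@@H]1[C@@]2(C)CCCC(C)(C)[C@@H]2CC[C@@]1(C)O[Si](C)(C)C
F2 | step 4 | diethyl 4-[(1R,2R,4aS,8aS)-2,5,5,8a-tetramethyl-2-(trimethylsilyloxy)decahydronaphthalen-1-yl]but-1-en-2-yl phosphate (not isolated) | C=C(OP(=O)(OCC)OCC)CC[C@@H]1[C@@]2(C)CCCC(C)(C)[C@@H]2CC[C@@]1(C)O[Si](C)(C)C
F3 | step 4 | {[(1R,2R,4aS,8aS)-1-(but-3-yn-1-yl)-2,5,5,8a-tetramethyldecahydronaphthalen-2-yl]oxy}trimethylsilane | C#CCC[C@@H]1[C@@]2(C)CCCC(C)(C)[C@@H]2CC[C@@]1(C)O[Si](C)(C)C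
F4 | step 4 | (1R,2R,4aS,8aS)-1-(but-3-yn-1-yl)-2,5,5,8a-tetramethyldecahydronaphthalen-2-ol | C#CCC[C@@H]1[C@@]2(C)CCCC(C)(C)[C@@H]2CC[C@@]1(C)O
F5 | step 7 | trimethyl{4-[(4aS,8aS)-2,5,5,8a-tetramethyl-3,4,4a,5,6,7,8,8a-octahydronaphthalen-1-yl]but-1-yn-1-yl}silane | CC1=C(CCC#C[Si](C)(C)C)[C@@]2(C)CCCC(C)(C)[C@@H]2CC1
F6 | step 7 | (2E)-2-{2-[(4aS,8aS)-2,5,5,8a-tetramethyl-3,4,4a,5,6,7,8,8a-octahydronaphthalen-1-yl]ethyl}-3-(trimethylsilyl)prop-2-en-1-ol | CC1=C(CC/C(=C\[Si](C)(C)C)CO)[C@@]2(C)CCCC(C)(C)[C@@H]2CC1
F7 | step 7 | (2E)-3-iodo-2-{2-[(4aS,8aS)-2,5,5,8a-tetramethyl-3,4,4a,5,6,7,8,8a-octahydronaphthalen-1-yl]ethyl}prop-2-en-1-ol | CC1=C(CC/C(=C\I)CO)[C@@]2(C)CCCC(C)(C)[C@@H]2CC1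
F8 | step 8 | MIDA boronate of (1E)-6-[(4aS,8aS)-2,5,5,8a-tetramethyl-3,4,4a,5,6,7,8,8a-octahydronaphthalen-1-yl]hex-1-en-3-yn-1-ylboronic acid | CC1=C(CCC#C/C=C/B3OC(=O)CN(C)CC(=O)O3)[C@@]2(C)CCCC(C)(C)[C@@H]2CC1
F9 | step 8 | formate ester of F10 (not isolated) | CC1=C(CC/C(=C\C=C\B3OC(=O)CN(C)CC(=O)O3)COC=O)[C@@]2(C)CCCC(C)(C)[C@@H]2CC1
F10 | step 8 | MIDA boronate of (1E,3E)-4-(hydroxymethyl)-6-[(4aS,8aS)-2,5,5,8a-tetramethyl-3,4,4a,5,6,7,8,8a-octahydronaphthalen-1-yl]hexa-1,3-dien-1-ylboronic acid | CC1=C(CC/C(=C\C=C\B3OC(=O)CN(C)CC(=O)O3)CO)[C@@]2(C)CCCC(C)(C)[C@@H]2CC1
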